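**Retrosynthetic overview** (cyclohexane numbering: C1 = CH bearing the chain, C2 = C(CH3)2, C3 = CHOH, C6 = C(=CH2))
1. The pyrone is attached last at its C3–CH2 bond by Tsuji–Trost allylation of commercial 4-hydroxy-6-methyl-2-pyrone; before that, the exocyclic C6=CH2 is taken back to a C6 ketone.
2. The cyclohexane, the only ring made in the route, is closed at the C2–C3 bond by a hydrogen-atom-transfer (HAT) radical cyclisation of an acyclic γ-keto aldehyde.
3. Enabling feature: quaternary C2 with its two methyls, together with ring CH C1, is the intact Me2C=CH terminus of a farnesyl chain, and C3 stands 1,4 to C6. With C6 as C=O the ring is a farnesyl terminus annulated by the four carbons of succinaldehyde, C2 being a tertiary radical born from an isopropenyl group and C3 an aldehyde carbon five atoms away.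
4. The precursor comes from farnesyl acetate by C12 oxidation and bromination, then an asymmetric chromium allylation of succinaldehyde mono-acetal through C10 (sets the future ring C1 stereocentre), oxidation and acetal hydrolysis.
5. Ring order: cyclohexane (step 6), then the ready-made pyrone ring (step 8).

Key step: step 6

Assumption: (2E,6E)-farnesyl acetate and 4,4-dimethoxybutanal are taken as catalogue compounds of single-isomer grade, and the ligand antipode for step 3 is assigned on compound 6 by Mosher ester analysis.

**Step 1**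
Reactants: 1 (2E,6E)-farnesyl acetate
Product: 2 (2E,6E,10E)-12-hydroxy-3,7,11-trimethyldodeca-2,6,10-trien-1-yl acetate
Conditions: SeO2 (cat.), t-BuOOH, salicylic acid (cat.), CH2Cl2, rt
Reagents that add atoms: tert-butyl hydroperoxide, CC(C)(C)OO (oxygen source, relayed by catalytic selenium dioxide, O=[Se]=O)
Why: Selenium dioxide allylic oxidation (ene reaction, then [2,3]-sigmatropic shift) should attack the most accessible, electron-rich terminal trisubstituted alkene at its (E)-methyl group, the 2,3-alkene being deactivated by the allylic acetate; no stereocentre is formed.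

**Step 2**
Reactants: 2 (2E,6E,10E)-12-hydroxy-3,7,11-trimethyldodeca-2,6,10-trien-1-yl acetate
Product: 3 (2E,6E,10E)-12-bromo-3,7,11-trimethyldodeca-2,6,10-trien-1-yl acetate
Conditions: CBr4, PPh3, CH2Cl2, 0 °C
Reagents that add atoms: carbon tetrabromide, BrC(Br)(Br)Br
Why: Appel bromination displaces the primary allylic alkoxyphosphonium ion by SN2 under neutral conditions, which should leave the acetate and all alkene geometries untouched.

**Step 3**
Reactants: 3 (2E,6E,10E)-12-bromo-3,7,11-trimethyldodeca-2,6,10-trien-1-yl acetate; 4 4,4-dimethoxybutanal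
Product: 6 (2E,6E,10S,11R)-11-hydroxy-14,14-dimethoxy-3,7-dimethyl-10-(prop-1-en-2-yl)tetradeca-2,6-dien-1-yl acetate, via trimethylsilyl ether 5 (not isolated)
Conditions: CrCl2 (10 mol %), chiral C2-symmetric 1,8-bis(oxazolin-2-yl)carbazole ligand (antipode giving the 11R carbinol), i-Pr2NEt, Mn powder, TMSCl, THF, rt; then TBAF, AcOH, THF, 0 °C
Reagents that add atoms: none
Why: Catalytic asymmetric Nozaki–Hiyama–Kishi allylation, in which the allylchromium species adds through its γ-carbon (C10) in a chair Zimmerman–Traxler transition state (isopropenyl-bearing stereocentre, anti relationship) while the chiral ligand on trivalent chromium selects the aldehyde face (11R, hence 10S); the silyl ether 5 is cleaved by buffered fluoride without touching acetal or acetate.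

**Step 4**
Reactants: 6 (2E,6E,10S,11R)-11-hydroxy-14,14-dimethoxy-3,7-dimethyl-10-(prop-1-en-2-yl)tetradeca-2,6-dien-1-yl acetate
Product: 7 (2E,6E,10S)-14,14-dimethoxy-3,7-dimethyl-11-oxo-10-(prop-1-en-2-yl)tetradeca-2,6-dien-1-yl acetate
Conditions: Dess–Martin periodinane, pyridine, CH2Cl2, 0 °C
Reagents that add atoms: none
Why: Buffered Dess–Martin oxidation gives the β,γ-unsaturated ketone without acid or base able to enolise it, so the C10 stereocentre and the deconjugated isopropenyl group should survive, while the C11 stereocentre is deliberately erased.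

**Step 5**
Reactants: 7 (2E,6E,10S)-14,14-dimethoxy-3,7-dimethyl-11-oxo-10-(prop-1-en-2-yl)tetradeca-2,6-dien-1-yl acetate
Product: 8 (2E,6E,10S)-3,7-dimethyl-11,14-dioxo-10-(prop-1-en-2-yl)tetradeca-2,6-dien-1-yl acetate
Conditions: LiBF4, MeCN/H2O (98:2), rt
Reagents that add atoms: water, O
Why: Mild Lewis-acid-assisted acetal hydrolysis should unmask the aldehyde under near-neutral conditions that avoid enolisation at C10, cationic polyene cyclisation and acetate loss.

**Step 6**
Reactants: 8 (2E,6E,10S)-3,7-dimethyl-11,14-dioxo-10-(prop-1-en-2-yl)tetradeca-2,6-dien-1-yl acetate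
Product: 11 (2E,6E)-9-[(1S,3S)-3-hydroxy-2,2-dimethyl-6-oxocyclohexyl]-3,7-dimethylnona-2,6-dien-1-yl acetate, via tertiary alkyl radical 9 (not isolated), via cyclohexyloxyl radical 10 (not isolated)
Conditions: Fe(acac)3 (30 mol %), PhSiH3, EtOH (0.02 M), 60 °C, Ar
Reagents that add atoms: none
Why: Fe(acac)3 and PhSiH3 in ethanol generate an iron hydride that transfers a hydrogen atom to the CH2 terminus of the isopropenyl group (Markovnikov HAT), so the carbon that becomes ring C2 appears as tertiary radical 9 and its former CH2 returns as the second methyl group. The nucleophilic radical adds 6-exo-trig to the aldehyde C=O (forming the C2–C3 bond and the cyclohexane), and alkoxyl radical 10 is reduced by divalent iron to the alkoxide and protonated by ethanol, which pulls the reversible addition forward. The closest known reaction type is the iron-hydride HAT-initiated reductive cyclisation of alkene-tethered ketones, together with the related intermolecular addition of unactivated alkenes to aldehydes. The new C3 stereocentre is controlled by the existing C1 stereocentre through a chair transition state with the C1 side chain equatorial and the iron-bound carbonyl oxygen pseudo-equatorial, giving the 1,3-cis (1S,3S) product, and ring-opening of 10 lets the alkoxyl epimers drain towards the diequatorial one; C2 is not stereogenic and C1, now α to the ketone, already has its preferred equatorial configuration. The step needs chemoselective HAT to the 1,1-disubstituted alkene over the two trisubstituted alkenes, secured by the unhindered terminal CH2, and capture by the aldehyde faster than 6-endo attack on the C6=C7 chain alkene or simple reduction, favoured by the four-atom tether and high dilution.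

**Step 7**
Reactants: 11 (2E,6E)-9-[(1S,3S)-3-hydroxy-2,2-dimethyl-6-oxocyclohexyl]-3,7-dimethylnona-2,6-dien-1-yl acetate
Product: 12 (2E,6E)-9-[(1R,3S)-3-hydroxy-2,2-dimethyl-6-methylidenecyclohexyl]-3,7-dimethylnona-2,6-dien-1-yl acetate
Conditions: Zn, CH2Br2, TiCl4, THF, 0 °C (pre-formed reagent); then 11, CH2Cl2, rt
Reagents that add atoms: dibromomethane, BrCBr
Why: Takai–Lombardo methylenation is non-basic and reaches hindered, enolisable ketones, so the C6 ketone should become the exocyclic methylene without epimerising C1 or attacking the acetate, the free hydroxyl only consuming reagent as a titanium alkoxide (the descriptor at C1 changes from S to R by priority only).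

**Step 8**
Reactants: 12 (2E,6E)-9-[(1R,3S)-3-hydroxy-2,2-dimethyl-6-methylidenecyclohexyl]-3,7-dimethylnona-2,6-dien-1-yl acetate; 13 4-hydroxy-6-methyl-2H-pyran-2-one
Product: 14 sartorypyrone D
Conditions: Pd(PPh3)4 (5 mol %), DBU, THF, 50 °C, excess 13
Reagents that add atoms: none
Why: Tsuji–Trost allylation, in which zerovalent palladium ionises the allylic acetate to a syn π-allyl complex and the soft C3 carbon of the pyronate attacks the unhindered primary terminus, should give the linear (E) C-allylated pyrone, any O-allyl ether re-ionising to the same complex.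

**Compound list**
1 | (2E,6E)-farnesyl acetate | CC(C)=CCC/C(C)=C/CC/C(C)=C/COC(C)=O | starting material
2 | (2E,6E,10E)-12-hydroxy-3,7,11-trimethyldodeca-2,6,10-trien-1-yl acetate | OC/C(C)=C/CC/C(C)=C/CC/C(C)=C/COC(C)=O | intermediate
3 | (2E,6E,10E)-12-bromo-3,7,11-trimethyldodeca-2,6,10-trien-1-yl acetate | BrC/C(C)=C/CC/C(C)=C/CC/C(C)=C/COC(C)=O | intermediate
4 | 4,4-dimethoxybutanal | COC(OC)CCC=O | starting material
5 | (2E,6E,10S,11R)-14,14-dimethoxy-3,7-dimethyl-10-(prop-1-en-2-yl)-11-(trimethylsilyloxy)tetradeca-2,6-dien-1-yl acetate | C=C(C)[C@@H]([C@H](O[Si](C)(C)C)CCC(OC)OC)CC/C(C)=C/CC/C(C)=C/COC(C)=O | intermediate (not isolated)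
6 | (2E,6E,10S,11R)-11-hydroxy-14,14-dimethoxy-3,7-dimethyl-10-(prop-1-en-2-yl)tetradeca-2,6-dien-1-yl acetate | C=C(C)[C@@H]([C@H](O)CCC(OC)OC)CC/C(C)=C/CC/C(C)=C/COC(C)=O | intermediate
7 | (2E,6E,10S)-14,14-dimethoxy-3,7-dimethyl-11-oxo-10-(prop-1-en-2-yl)tetradeca-2,6-dien-1-yl acetate | C=C(C)[C@@H](C(=O)CCC(OC)OC)CC/C(C)=C/CC/C(C)=C/COC(C)=O | intermediate
8 | (2E,6E,10S)-3,7-dimethyl-11,14-dioxo-10-(prop-1-en-2-yl)tetradeca-2,6-dien-1-yl acetate | C=C(C)[C@@H](C(=O)CCC=O)CC/C(C)=C/CC/C(C)=C/COC(C)=O | intermediate
9 | tertiary alkyl radical from HAT to the isopropenyl group of 8 | C[C](C)[C@@H](C(=O)CCC=O)CC/C(C)=C/CC/C(C)=C/COC(C)=O | intermediate (not isolated)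
10 | cyclohexyloxyl radical (O-centred radical of 11) | O=C1CC[C@H]([O])C(C)(C)[C@@H]1CC/C(C)=C/CC/C(C)=C/COC(C)=O | intermediate (not isolated)
11 | (2E,6E)-9-[(1S,3S)-3-hydroxy-2,2-dimethyl-6-oxocyclohexyl]-3,7-dimethylnona-2,6-dien-1-yl acetate | O=C1CC[C@H](O)C(C)(C)[C@@H]1CC/C(C)=C/CC/C(C)=C/COC(C)=O | intermediate
12 | (2E,6E)-9-[(1R,3S)-3-hydroxy-2,2-dimethyl-6-methylidenecyclohexyl]-3,7-dimethylnona-2,6-dien-1-yl acetate | C=C1CC[C@H](O)C(C)(C)[C@@H]1CC/C(C)=C/CC/C(C)=C/COC(C)=O | intermediate
13 | 4-hydroxy-6-methyl-2H-pyran-2-one | Cc1cc(O)cc(=O)o1 | starting material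
14 | sartorypyrone D, 4-hydroxy-3-[(2E,6E)-9-[(1R,3S)-3-hydroxy-2,2-dimethyl-6-methylidenecyclohexyl]-3,7-dimethylnona-2,6-dien-1-yl]-6-methyl-2H-pyran-2-one | C=C1CC[C@H](O)C(C)(C)[C@@H]1CC/C(C)=C/CC/C(C)=C/Cc1c(O)cc(C)oc1=O | target

**Totals**
Total step count: 8. Longest linear sequence: 8 steps (1 to 14); 4 and 13 are purchased and enter at steps 3 and 8.

**Steps most likely to fail**

Step 6. The addition of radical 9 to the aldehyde is reversible. If β-scission of alkoxyl radical 10 outruns its reduction, the isopropenyl group is merely hydrogenated. Further risks are 6-endo attack on the C6=C7 alkene, hydrogen-atom return that moves the alkene into conjugation with the ketone, and weak face selectivity at C3. The fallback sets out from 8 and comes back at 11 and uses known cobalt/chromium radical–polar crossover chemistry. Cobalt-hydride HAT (Co(salen)Cl catalyst, PhSiH3, THF) in the presence of CrCl2 lets divalent chromium capture the tertiary radical as the tertiary alkylchromium dichloride F1. This adds to the aldehyde, chemoselectively over the ketone, in a polar and irreversible Nozaki–Hiyama-type step through a cyclic transition state with the side chain equatorial, giving the chromium alkoxide of 11 F2. Turnover and aqueous work-up release 11. The reversible alkoxyl-radical stage is thereby removed.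

Step 3. Ligand control of the aldehyde face or the anti preference may be insufficient with this functionalised bromide, Wurtz-type homocoupling may consume 3, and TMSCl may erode the acetal. The fallback sets out from 3 and comes back at 6. Ligand-free borylation (B2pin2, Pd2(dba)3 cat., THF, rt; the bromide ionises far faster than the acetate) should give (2E,6E,10E)-3,7,11-trimethyl-12-(4,4,5,5-tetramethyl-1,3,2-dioxaborolan-2-yl)dodeca-2,6,10-trien-1-yl acetate F3. Its allylboration of 4 under a BINOL-derived chiral phosphoric acid (TRIP antipode giving 11R, toluene, −30 °C) proceeds through a closed chair transition state to the pinacol borate ester of 6 F4, which aqueous work-up converts into 6.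

Step 8. Regio- and geometric control in the π-allyl intermediate may be lost (branched isomer, E/Z scrambling), and double allylation at pyrone C3 may occur. The fallback sets out from 12 and comes back at 14 by SN2 chemistry. Methanolysis (K2CO3, MeOH, rt) should give (2E,6E)-9-[(1R,3S)-3-hydroxy-2,2-dimethyl-6-methylidenecyclohexyl]-3,7-dimethylnona-2,6-dien-1-ol F5. Corey–Kim bromination (NBS, Me2S, CH2Cl2, −20 °C), selective for the allylic over the hindered secondary alcohol, should give (1S,3R)-3-[(3E,7E)-9-bromo-3,7-dimethylnona-3,7-dien-1-yl]-2,2-dimethyl-4-methylidenecyclohexan-1-ol F6. C3-alkylation of excess 13 (K2CO3, DMF, rt) then gives 14 with the (E)-geometry fixed by the bromide.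

**Further compounds**
F1 | step 6 | tertiary alkylchromium dichloride derived from 8 (not isolated) | CC(C)([Cr](Cl)Cl)[C@@H](C(=O)CCC=O)CC/C(C)=C/CC/C(C)=C/COC(C)=O
F2 | step 6 | chromium alkoxide of 11 (not isolated) | O=C1CC[C@H](O[Cr](Cl)Cl)C(C)(C)[C@@H]1CC/C(C)=C/CC/C(C)=C/COC(C)=O
F3 | step 3 | (2E,6E,10E)-3,7,11-trimethyl-12-(4,4,5,5-tetramethyl-1,3,2-dioxaborolan-2-yl)dodeca-2,6,10-trien-1-yl acetate | CC1(C)OB(C/C(C)=C/CC/C(C)=C/CC/C(C)=C/COC(C)=O)OC1(C)C
F4 | step 3 | pinacol borate ester of 6 (not isolated) | C=C(C)[C@@H]([C@H](OB1OC(C)(C)C(C)(C)O1)CCC(OC)OC)CC/C(C)=C/CC/C(C)=C/COC(C)=O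
F5 | step 8 | (2E,6E)-9-[(1R,3S)-3-hydroxy-2,2-dimethyl-6-methylidenecyclohexyl]-3,7-dimethylnona-2,6-dien-1-ol | C=C1CC[C@H](O)C(C)(C)[C@@H]1CC/C(C)=C/CC/C(C)=C/CO
F6 | step 8 | (1S,3R)-3-[(3E,7E)-9-bromo-3,7-dimethylnona-3,7-dien-1-yl]-2,2-dimethyl-4-methylidenecyclohexan-1-ol | C=C1CC[C@H](O)C(C)(C)[C@@H]1CC/C(C)=C/CC/C(C)=C/CBr
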